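**Remark on numbering (assumption).** The skeleton is numbered as an eremophilane: C1–C10 for the decalin (ring A = C1–C5 and C10, ring B = C5–C10), C11–C13 for the three-carbon unit on C7, methyl groups on C4 and C5. β is the face of the C5 methyl group. Tricyclic furans are named as 10βH-furanoeremophilanes (4β,5β-dimethyl, furan oxygen between C8 and C12). 3,4-Dibromofuran, methyl 4-oxobutanoate, (E)-non-3-en-2-one and both enantiomers of pentane-2,4-diol are taken as purchasable.

## Analysis of the target

Target 34 is a cis-fused decalin of the eremophilane type, acylated at O3 with (2E,4E,6E)-5-methyldodeca-2,4,6-trienoic acid. Five contiguous stereocentres run C3–C4–C5–C10–C9 (3R,4R,5R,9R,10S): the C4 and C5 methyl groups, H10 and the C9 hydroxyl lie on the β face, the C3 acyloxy group on the α face, and C5 is quaternary. Ring B holds an α-ketol (C8=O, C9–OH) conjugated to a tetrasubstituted exocyclic alkene C7=C11 of Z geometry, which carries the C13 methyl and the C12 hydroxymethyl group. This Z-γ-hydroxy enone is formally the hydrate of a furan. It can close to a hemiketal and lose water to the aromatic furan under acid, so it has to be unveiled last and kept near neutrality; the trienoate must be spared strong nucleophiles, light and unselective oxidants. The hard points are the vicinal cis methyl groups at C4/C5 on a quaternary centre of a cis ring fusion, the C9 carbinol next to that fusion, the fixed Z geometry of a tetrasubstituted alkene, and the telling apart of three oxygenated positions (C3, C9, C12). The strategy rests on reading C8(=O)–C7=C11(C13)–C12–OH as an opened 3-methylfuran with oxygen between C8 and C12. As a furan this unit fixes the alkene geometry, protects C8 and C12, and makes C9 a furfuryl carbon which, as an acetal, can start a cationic ring closure through C10, C5 and C4.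

## Retrosynthetic reasoning

**34 ⇒ 33 ⇒ 32.** The C12 alcohol is taken back to the aldehyde of enedione 33, and 33 to furan 32, by closing the C8–O–C12 ring. No C–C bond is cut; the Z alkene and the C8/C12 oxygenation become one aromatic ring that survives everything before it. Forward, the furan must be oxidised in the presence of the trienoate, and the aldehyde of 33 reduced in the presence of the C8 ketone without acid.

**32 ⇒ 25 + 30.** The ester C–O bond at C3 is cut last among the skeletal bonds, because the trienoic acid 30 is the most sensitive part and is best introduced on a robust furan. The C9 hydroxyl is masked as the silyl ether in 25 so that only O3 is acylated.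

**25 ⇒ 24 ⇒ 23 ⇒ 22 ⇒ 21.** The C3 alcohol comes from the C3 ketone of 24. The auxiliary ether at C9 of 21 is removed first (oxidation to 22, β-elimination to 23), because its free hydroxyl would compete in every later step. Once the small C9 oxygen substituent is equatorial, the 3α-alcohol is the more stable epimer, so the reduction is planned under product-stability control.

**21 ⇒ 20 (key disconnection).** The C9–C10 and C4–C5 bonds are cut together. This opens both carbocycles and removes four stereocentres (C4, C5, C9, C10) in one operation, and traces them to two alkene geometries and one chiral acetal. Cutting elsewhere would either leave the quaternary C5 to be made on a ring or separate the furan from the decalin. Forward, the acetal carbon C9 must be attacked by C10 of a Z olefin and the resulting C5 cation by C4 of an E-enol silane.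

**20 ⇒ 19.** The enol silane is the element that is hard to make cleanly from an ethyl ketone, since both α-carbons are methylene groups. It is therefore derived from the 2-silyloxy-1,3-diene 19 by 1,4-addition of dihydrogen. The position of the diene fixes the regiochemistry, and the s-cis geometry of the metal-bound diene fixes the enol geometry.

**19 ⇒ 12 + 17.** The C6–C5 bond (sp3–sp2) is cut between the furylmethyl carbon and the vinyl carbon. This gives two fragments of similar size, and the Z geometry of the vinyl iodide 17 is carried over unchanged. Forward, a furylmethylzinc species from chloride 12 is coupled with 17.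

**12 ⇒ 10 ⇒ 7 ⇒ 5 + 6; 5 ⇒ 3 ⇒ 1.** The chloromethyl group comes from alcohol 10, and this from bromide 7 by halogen–metal exchange and a one-carbon electrophile. Acetal 7 is made from aldehyde 5 and diol 6. The substitution pattern of the furan (C9 on C8, C6 on C7, methyl on C11) is written onto 3,4-dibromofuran 1 by three successive metalations. Each is directed by the substituent that is already in place.

**17 ⇒ 16 ⇒ 15 ⇒ 14 ⇒ 13.** The silyloxy diene is the enol derivative of vinyl ketone 16, which has only one enolisable position. Ketone 16 comes from Weinreb amide 15 and this from ester 14. The Z vinyl iodide of 14 is cut at C10=C5 to aldehyde 13 and an α-iodo ylide.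

**30 ⇒ 29 ⇒ 28 ⇒ 27 ⇒ 26.** The trienoic acid is cut at C2=C3 (condensation of dienal 29 with a malonate unit) and at C4=C5 (olefination of enone 26). Both E geometries are set by thermodynamically biased olefinations.

## Alternatives that were turned down

**Alternative 1:** The decalin is cut at C5–C6 and traced to a bridged bicyclo[2.2.2]octenol from masked ortho-quinone Diels–Alder chemistry. In the forward step, an anionic oxy-Cope shift of the potassium alkoxide forms C5–C6, breaks C3–C8 and gives A1 (cis-fused 9,9-dimethoxy-4,5-dimethyloctal-3-en-8-one).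
- For: a concerted [3,3] shift sets the cis fusion and the quaternary C5 reliably. The C8/C9 oxygen pattern arrives as an α-keto ketal. The C3=C4 alkene of A1 could give the 3α-hydroxy-4β-methyl pair in one syn hydroboration from the face away from the C5 methyl. On certainty of ring formation this route is stronger than the chosen one.
- Against: the sequence has no element of absolute control. The C9 ketal must later be turned into one carbinol epimer beside a ketone. The C11–C13 unit has to be attached at C7 after the fact, where the Z geometry of a tetrasubstituted enone would be left to an unbiased condensation.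
- Comparison: the chosen route brings all fifteen skeletal carbons, the C9 oxygen and the alkene geometry into the cyclisation substrate, and it derives absolute configuration from a commercial diol. It pays with a less secure key step.

**Alternative 2:** Ring B is cut at C5–C10 and C6–C7. In the forward step an intramolecular Diels–Alder reaction joins an isopropenyl ketone (C5=C6) to a 2-silyloxy-3-alkoxy diene (C7 to C10) across a three-atom tether and gives A2 (cis-fused 3α-silyloxy-9-alkoxy-8-silyloxy-5-methyloctal-8-en-4-one).
- For: both rings close in a thermal, predictable step. The absolute configuration is relayed from the C3 stereocentre in the substrate, with no auxiliary to remove. The C8/C9 acyloin is present as a regio-defined enediol diether. In these respects it is at least as strong as the chosen route.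
- Against: C4 is a ketone in A2 and must be converted into a CH–CH3 centre cis to the C5 methyl (olefination and face-selective hydrogenation next to a quaternary carbon). C9 is then set by protonation of an enol ether. The C11–C13 unit and its Z geometry remain to be solved on a hindered α-ketol.
- Comparison: the chosen route sets C4 in the ring closure itself and needs no C–C bond formation afterwards, so it is shorter after the key step.

**Alternative 3:** Ring A is cut at C1–C10. In the forward step a primary C1 radical (tin hydride, AIBN) adds 6-exo to one enone arm of a 4-methyl-4-alkylcyclohexadienone and gives A3 (cis-fused 3β-silyloxy-4,5-dimethyloctal-6-en-8-one).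
- For: the dienone is easily made by phenol dearomatisation. The vicinal methyl groups are set before the ring closure (C4 by acyclic stereocontrol, C5 as the dienone carbon). The cyclisation is of a well-tried kind and leaves an enone for further work.
- Against: the choice between the two enone arms depends on a side-chain stereocentre. A3 carries the 3β oxygen, which must be inverted. The C9 hydroxyl has to be introduced by enolate oxidation with facial control. C7 must be alkylated and the alkene moved from C6=C7 to C7=C11 with Z geometry. Tin reagents are needed.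
- Comparison: the chosen route is less proven in its key step but ends with far fewer operations on the ring system, and it never has to build the Z-tetrasubstituted alkene.

Key step: step 12

## Route

Step 1
Reactants: 1 3,4-dibromofuran
Product: 3 3-bromo-4-methylfuran, via 3-bromo-4-lithiofuran 2 (not isolated)
Conditions: n-BuLi (1.0 equiv), Et2O, −78 °C; MeI, −78 °C → rt
Reagents that add atoms: iodomethane, CI
Why: Bromine–lithium exchange of one of the two equivalent bromines is fast at −78 °C and the 3-furyllithium is stable at that temperature; methylation installs the future C13 methyl group.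

Step 2
Reactants: 3 3-bromo-4-methylfuran
Product: 5 3-bromo-4-methylfuran-2-carbaldehyde, via 3-bromo-2-lithio-4-methylfuran 4 (not isolated)
Conditions: LiN(i-Pr)2, THF, −78 °C; DMF, −78 → 0 °C; aq. NH4Cl
Reagents that add atoms: N,N-dimethylformamide, CN(C)C=O
Why: The amide base deprotonates rather than exchanges, and the α-position flanked by the ring oxygen and the C–Br bond is the most acidic, so the formyl group (future C9) enters next to the bromine and not next to the methyl group (directed ortho-type lithiation, formylation).

Step 3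
Reactants: 5 3-bromo-4-methylfuran-2-carbaldehyde; 6 (2S,4S)-pentane-2,4-diol
Product: 7 (4S,6S)-2-(3-bromo-4-methylfuran-2-yl)-4,6-dimethyl-1,3-dioxane
Conditions: PPTS (cat.), benzene, reflux, Dean–Stark
Reagents that add atoms: none
Why: Acid-catalysed acetalisation with removal of water; because the diol is C2-symmetric the acetal carbon is not a stereocentre and a single acetal results.

Step 4
Reactants: 7 (4S,6S)-2-(3-bromo-4-methylfuran-2-yl)-4,6-dimethyl-1,3-dioxane
Product: 10 {2-[(4S,6S)-4,6-dimethyl-1,3-dioxan-2-yl]-4-methylfuran-3-yl}methanol, via lithiated furan acetal 8 (not isolated), via 3-formylfuran acetal 9 (not isolated)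
Conditions: n-BuLi, THF, −78 °C; DMF, −78 °C; MeOH, NaBH4, 0 °C
Reagents that add atoms: N,N-dimethylformamide, CN(C)C=O
Why: Bromine–lithium exchange gives a 3-furyllithium held by the neighbouring acetal oxygens; formylation and borohydride reduction in the same flask give the C6 carbinol, and the acetal is inert to all three reagents.

Step 5
Reactants: 10 {2-[(4S,6S)-4,6-dimethyl-1,3-dioxan-2-yl]-4-methylfuran-3-yl}methanol
Product: 12 (4S,6S)-2-[3-(chloromethyl)-4-methylfuran-2-yl]-4,6-dimethyl-1,3-dioxane, via mesylate 11 (not isolated)
Conditions: MsCl, Et3N, CH2Cl2, 0 °C; LiCl, DMF, rt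
Reagents that add atoms: lithium chloride, [Li+].[Cl-]
Why: Mesylation and chloride displacement run under basic conditions that leave the acetal untouched; the chloride is chosen over the bromide because it inserts zinc with little homocoupling.

Step 6
Reactants: 13 methyl 4-oxobutanoate
Product: 14 methyl (Z)-5-iodohex-4-enoate
Conditions: [Ph3PEt]I, n-BuLi, THF, rt; I2, −78 °C; NaN(SiMe3)2, −20 °C; 13, −78 °C → rt
Reagents that add atoms: ethyltriphenylphosphonium iodide, CC[P+](c1ccccc1)(c1ccccc1)c1ccccc1.[I-]; iodine, II
Why: Stork–Zhao-type Wittig olefination with the α-iodo ylide; the unstabilised ylide reacts under kinetic control to place iodine cis to the chain, which is the Z geometry needed for the C5=C10 olefin, and the ester is not attacked at low temperature.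

Step 7
Reactants: 14 methyl (Z)-5-iodohex-4-enoate
Product: 15 (Z)-5-iodo-N-methoxy-N-methylhex-4-enamide
Conditions: MeNH(OMe)·HCl, i-PrMgCl, THF, −20 °C
Reagents that add atoms: N,O-dimethylhydroxylamine hydrochloride, CNOC.Cl
Why: Aminolysis of the ester by the magnesium amide gives the Weinreb amide; at −20 °C the alkenyl iodide does not undergo exchange.

Step 8
Reactants: 15 (Z)-5-iodo-N-methoxy-N-methylhex-4-enamide
Product: 16 (Z)-7-iodoocta-1,6-dien-3-one
Conditions: CH2=CHMgBr, THF, −78 → 0 °C; inverse quench into cold aq. HCl
Reagents that add atoms: vinylmagnesium bromide, C=C[Mg]Br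
Why: Weinreb ketone synthesis; the chelated adduct prevents over-addition, and the acidic inverse quench keeps the liberated amine from adding to the vinyl ketone.

Step 9
Reactants: 16 (Z)-7-iodoocta-1,6-dien-3-one
Product: 17 tert-butyl{[(3Z,6Z)-7-iodoocta-1,3,6-trien-3-yl]oxy}dimethylsilane
Conditions: TBSOTf, Et3N, Et2O, 0 °C
Reagents that add atoms: tert-butyldimethylsilyl trifluoromethanesulfonate, CC(C)(C)[Si](C)(C)OS(=O)(=O)C(F)(F)F
Why: Soft enolisation of a vinyl ketone can only occur at C2, so the 2-silyloxy-1,3-diene is regiodefined; it is expected as the Z enol ether (chain trans to the vinyl group), the isomer that can reach the s-cis form.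

Step 10
Reactants: 12 (4S,6S)-2-[3-(chloromethyl)-4-methylfuran-2-yl]-4,6-dimethyl-1,3-dioxane; 17 tert-butyl{[(3Z,6Z)-7-iodoocta-1,3,6-trien-3-yl]oxy}dimethylsilane
Product: 19 (4S,6S)-2-{3-[(2Z,5Z)-6-(tert-butyldimethylsilyloxy)-2-methylocta-2,5,7-trien-1-yl]-4-methylfuran-2-yl}-4,6-dimethyl-1,3-dioxane, via furylmethylzinc chloride 18 (not isolated)
Conditions: Zn, LiCl, THF, rt; 17, Pd(PPh3)4 (5 mol %), THF, rt
Reagents that add atoms: none
Why: LiCl-promoted zinc insertion into the heterobenzylic chloride followed by Negishi coupling with the alkenyl iodide forms the C6–C5 bond with retention of the Z geometry; acetal and silyl dienol ether are inert to the organozinc and to zerovalent palladium.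

Step 11
Reactants: 19 (4S,6S)-2-{3-[(2Z,5Z)-6-(tert-butyldimethylsilyloxy)-2-methylocta-2,5,7-trien-1-yl]-4-methylfuran-2-yl}-4,6-dimethyl-1,3-dioxane
Product: 20 (4S,6S)-2-{3-[(2Z,6E)-6-(tert-butyldimethylsilyloxy)-2-methylocta-2,6-dien-1-yl]-4-methylfuran-2-yl}-4,6-dimethyl-1,3-dioxane
Conditions: (η6-naphthalene)Cr(CO)3 (20 mol %), H2 (40 atm), THF, 40 °C
Reagents that add atoms: none
Why: Arene–Cr(CO)3 catalysts add dihydrogen 1,4 across conjugated dienes held in the s-cis form, so hydrogen goes to C2 and to the terminal CH2 and the new C3=C4 bond forms with C2 and the new methyl group cis, which is the E enol silane; its position is fixed by the diene, and the isolated trisubstituted olefin, the furan and the acetal are not substrates for this catalyst.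

Step 12
Reactants: 20 (4S,6S)-2-{3-[(2Z,6E)-6-(tert-butyldimethylsilyloxy)-2-methylocta-2,6-dien-1-yl]-4-methylfuran-2-yl}-4,6-dimethyl-1,3-dioxane
Product: 21 9β-{[(2S,4S)-4-hydroxypentan-2-yl]oxy}-10βH-furanoeremophilan-3-one
Conditions: TiCl4 (3 equiv), 2,6-di-tert-butyl-4-methylpyridine, CH2Cl2, −78 °C; MeOH–Et3N, then aq. NaHCO3
Reagents that add atoms: none
Why: TiCl4 binds the acetal oxygen flanked by the axial methyl group and ionises that C9–O bond, the Z-trisubstituted olefin attacks C9 through C10 on the side away from the leaving oxygen, and the tertiary C5 cation is captured by C4 of the enol silane while chloride takes the silyl group and frees the C3 ketone. The closest known reaction is the acetal-initiated cation–olefin polycyclisation of chiral pentane-2,4-diol acetals with an enol-derived terminator, applied here to a furfurylic acetal carbon and a Z olefin. Ring B closes 6-endo (C9–C10, the C5=C10 bond inside the forming ring, chair-like with the furan edge flat), and ring A closes 6-endo at the cation with the enol double bond inside the ring (C4–C5). C9 is set by the auxiliary through invertive opening, which from the (S,S)-acetal gives the 9R ether. C10 and C5 are set by the olefin geometry: anti addition across the Z olefin puts C1 axial and C4 equatorial on ring B, so H10 and the C5 methyl group end on the same face (cis fusion). C4 is set by the enol silane geometry: in the chair that closes ring A the methyl group cis to C2 becomes axial and therefore cis to the C5 methyl group. The step needs the retained alkoxy group to sit pseudo-axial on ring B, the orientation normally preferred in acetal-initiated closures, because only this places O9 cis to H10 and ties the (S,S)-auxiliary to the natural carbocycle; the planar furan edge could change this, and it is the least secure point. Chemoselectivity rests on reach: the enol silane cannot meet C9 in a normal ring, the olefin can only give a six-membered ring through C10, and the nucleophilic C12 of the furan cannot reach either cation.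

Step 13
Reactants: 21 9β-{[(2S,4S)-4-hydroxypentan-2-yl]oxy}-10βH-furanoeremophilan-3-one
Product: 22 9β-{[(2S)-4-oxopentan-2-yl]oxy}-10βH-furanoeremophilan-3-one
Conditions: Dess–Martin periodinane, NaHCO3, CH2Cl2, rt
Reagents that add atoms: none
Why: Dess–Martin oxidation of the only hydroxyl group under buffered, near-neutral conditions that spare the furan and do not enolise the C3 ketone.

Step 14
Reactants: 22 9β-{[(2S)-4-oxopentan-2-yl]oxy}-10βH-furanoeremophilan-3-one
Product: 23 9β-hydroxy-10βH-furanoeremophilan-3-one
Conditions: Bn2NH2+ CF3CO2−, benzene, 50 °C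
Reagents that add atoms: none
Why: β-Elimination (retro-oxa-Michael) of the β-alkoxy methyl ketone through its enamine expels the C9 alkoxide without touching the C9–O bond, so C9 keeps its configuration; the hindered C3 ketone condenses with the amine far more slowly, and with the C9 oxygen equatorial the 4β-methyl epimer is also the more stable one.

Step 15
Reactants: 23 9β-hydroxy-10βH-furanoeremophilan-3-one
Product: 24 9β-(triethylsilyloxy)-10βH-furanoeremophilan-3-one
Conditions: TESCl, imidazole, DMAP (cat.), DMF, rt
Reagents that add atoms: chlorotriethylsilane, CC[Si](Cl)(CC)CC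
Why: Silylation masks the furfuryl alcohol so that only O3 is acylated later; the triethylsilyl group is removable with buffered fluoride in the presence of the trienoate.

Step 16
Reactants: 24 9β-(triethylsilyloxy)-10βH-furanoeremophilan-3-one
Product: 25 9β-(triethylsilyloxy)-10βH-furanoeremophilan-3α-ol
Conditions: SmI2, THF–H2O, 0 °C → rt
Reagents that add atoms: none
Why: Single-electron (ketyl) reduction with SmI2 protonates under product-stability control and should give the equatorial 3α-alcohol, trans to the C4 methyl group, which sets C3; in the chair that keeps the C9 silyloxy group equatorial the C5 methyl group is axial on ring A and would steer hydride reagents to the 3β-epimer, which is why a hydride is not used.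

Step 17
Reactants: 26 (E)-non-3-en-2-one
Product: 27 ethyl (2E,4E)-3-methyldeca-2,4-dienoate
Conditions: (EtO)2P(O)CH2CO2Et, NaH, THF, 0 °C → reflux
Reagents that add atoms: triethyl phosphonoacetate, CCOC(=O)CP(=O)(OCC)OCC
Why: Horner–Wadsworth–Emmons olefination of the methyl ketone adds 1,2 and favours the 2E isomer (ester trans to the larger alkenyl group); the minor 2Z isomer is removed by chromatography.

Step 18
Reactants: 27 ethyl (2E,4E)-3-methyldeca-2,4-dienoate
Product: 28 (2E,4E)-3-methyldeca-2,4-dien-1-ol
Conditions: i-Bu2AlH, CH2Cl2, −78 → 0 °C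
Reagents that add atoms: none
Why: 1,2-Reduction of the conjugated ester to the allylic alcohol by the aluminium hydride without touching the diene.

Step 19
Reactants: 28 (2E,4E)-3-methyldeca-2,4-dien-1-ol
Product: 29 (2E,4E)-3-methyldeca-2,4-dienal
Conditions: MnO2, CH2Cl2, rt
Reagents that add atoms: none
Why: Selective oxidation of the allylic alcohol to the dienal with retention of both alkene geometries.

Step 20
Reactants: 29 (2E,4E)-3-methyldeca-2,4-dienal
Product: 30 (2E,4E,6E)-5-methyldodeca-2,4,6-trienoic acid
Conditions: CH2(CO2H)2, pyridine, piperidine (cat.), 80 °C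
Reagents that add atoms: malonic acid, OC(=O)CC(=O)O
Why: Knoevenagel condensation in the Doebner modification; decarboxylation of the alkylidene malonic acid gives the E acid directly, with no ester hydrolysis needed on the triene.

Step 21
Reactants: 25 9β-(triethylsilyloxy)-10βH-furanoeremophilan-3α-ol; 30 (2E,4E,6E)-5-methyldodeca-2,4,6-trienoic acid
Product: 31 9β-(triethylsilyloxy)-10βH-furanoeremophilan-3α-yl (2E,4E,6E)-5-methyldodeca-2,4,6-trienoate
Conditions: EDCI·HCl, DMAP, CH2Cl2, rt
Reagents that add atoms: none
Why: Steglich esterification acylates the only free hydroxyl group with retention at C3; the equatorial 3α-alcohol is accessible and the conditions do not isomerise the triene.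

Step 22
Reactants: 31 9β-(triethylsilyloxy)-10βH-furanoeremophilan-3α-yl (2E,4E,6E)-5-methyldodeca-2,4,6-trienoate
Product: 32 9β-hydroxy-10βH-furanoeremophilan-3α-yl (2E,4E,6E)-5-methyldodeca-2,4,6-trienoate
Conditions: Bu4NF, AcOH, THF, 0 °C → rt
Reagents that add atoms: none
Why: Buffered fluoride removes the silyl ether without ester cleavage and without ionising the furfuryl C9–O bond.

Step 23
Reactants: 32 9β-hydroxy-10βH-furanoeremophilan-3α-yl (2E,4E,6E)-5-methyldodeca-2,4,6-trienoate
Product: 33 (7(11)Z)-9β-hydroxy-8,12-dioxo-10βH-eremophil-7(11)-en-3α-yl (2E,4E,6E)-5-methyldodeca-2,4,6-trienoate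
Conditions: dimethyldioxirane (1.0 equiv), acetone, −78 → −20 °C
Reagents that add atoms: dimethyldioxirane, CC1(C)OO1
Why: The trialkylfuran is far more electron-rich than the ester-conjugated triene and is epoxidised first; ring opening gives the cis-enedione, whose Z geometry is inherited from the ring, and a bridgehead alkene would be needed for the C9 hydroxyl to add to C12, so it stays free.

Step 24
Reactants: 33 (7(11)Z)-9β-hydroxy-8,12-dioxo-10βH-eremophil-7(11)-en-3α-yl (2E,4E,6E)-5-methyldodeca-2,4,6-trienoate
Product: 34 (7(11)Z)-9β,12-dihydroxy-8-oxo-10βH-eremophil-7(11)-en-3α-yl (2E,4E,6E)-5-methyldodeca-2,4,6-trienoate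
Conditions: NaBH4 (limiting), EtOH–CH2Cl2, −78 °C; pH 7 buffer
Reagents that add atoms: none
Why: At −78 °C borohydride reduces the aldehyde much faster than the hindered, α-oxygenated C8 ketone, and the tetrasubstituted alkene resists conjugate addition; neutral work-up avoids cyclodehydration of the Z-γ-hydroxy enone to the furan.

## Compound list

1 | 3,4-dibromofuran | Brc1cocc1Br | starting material
2 | 3-bromo-4-lithiofuran | [Li]c1cocc1Br | intermediate (not isolated)
3 | 3-bromo-4-methylfuran | Cc1cocc1Br | intermediate
4 | 3-bromo-2-lithio-4-methylfuran | [Li]c1occ(C)c1Br | intermediate (not isolated)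
5 | 3-bromo-4-methylfuran-2-carbaldehyde | O=Cc1occ(C)c1Br | intermediate
6 | (2S,4S)-pentane-2,4-diol | C[C@H](O)C[C@H](C)O | starting material
7 | (4S,6S)-2-(3-bromo-4-methylfuran-2-yl)-4,6-dimethyl-1,3-dioxane | Cc1coc(C2O[C@@H](C)C[C@H](C)O2)c1Br | intermediate
8 | {2-[(4S,6S)-4,6-dimethyl-1,3-dioxan-2-yl]-4-methylfuran-3-yl}lithium | Cc1coc(C2O[C@@H](C)C[C@H](C)O2)c1[Li] | intermediate (not isolated)
9 | 2-[(4S,6S)-4,6-dimethyl-1,3-dioxan-2-yl]-4-methylfuran-3-carbaldehyde | Cc1coc(C2O[C@@H](C)C[C@H](C)O2)c1C=O | intermediate (not isolated)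
10 | {2-[(4S,6S)-4,6-dimethyl-1,3-dioxan-2-yl]-4-methylfuran-3-yl}methanol | Cc1coc(C2O[C@@H](C)C[C@H](C)O2)c1CO | intermediate
11 | {2-[(4S,6S)-4,6-dimethyl-1,3-dioxan-2-yl]-4-methylfuran-3-yl}methyl methanesulfonate | Cc1coc(C2O[C@@H](C)C[C@H](C)O2)c1COS(C)(=O)=O | intermediate (not isolated)
12 | (4S,6S)-2-[3-(chloromethyl)-4-methylfuran-2-yl]-4,6-dimethyl-1,3-dioxane | Cc1coc(C2O[C@@H](C)C[C@H](C)O2)c1CCl | intermediate
13 | methyl 4-oxobutanoate | COC(=O)CCC=O | starting material
14 | methyl (Z)-5-iodohex-4-enoate | COC(=O)CC/C=C(/C)I | intermediate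
15 | (Z)-5-iodo-N-methoxy-N-methylhex-4-enamide | CON(C)C(=O)CC/C=C(/C)I | intermediate
16 | (Z)-7-iodoocta-1,6-dien-3-one | C=CC(=O)CC/C=C(/C)I | intermediate
17 | tert-butyl{[(3Z,6Z)-7-iodoocta-1,3,6-trien-3-yl]oxy}dimethylsilane | C=C/C(O[Si](C)(C)C(C)(C)C)=C/C/C=C(/C)I | intermediate
18 | ({2-[(4S,6S)-4,6-dimethyl-1,3-dioxan-2-yl]-4-methylfuran-3-yl}methyl)zinc chloride | Cc1coc(C2O[C@@H](C)C[C@H](C)O2)c1C[Zn]Cl | intermediate (not isolated)
19 | (4S,6S)-2-{3-[(2Z,5Z)-6-(tert-butyldimethylsilyloxy)-2-methylocta-2,5,7-trien-1-yl]-4-methylfuran-2-yl}-4,6-dimethyl-1,3-dioxane | Cc1coc(C2O[C@@H](C)C[C@H](C)O2)c1C/C(C)=C\C/C=C(\O[Si](C)(C)C(C)(C)C)C=C | intermediate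
20 | (4S,6S)-2-{3-[(2Z,6E)-6-(tert-butyldimethylsilyloxy)-2-methylocta-2,6-dien-1-yl]-4-methylfuran-2-yl}-4,6-dimethyl-1,3-dioxane (key-step precursor) | Cc1coc(C2O[C@@H](C)C[C@H](C)O2)c1C/C(C)=C\CC\C(O[Si](C)(C)C(C)(C)C)=C/C | intermediate
21 | 9β-{[(2S,4S)-4-hydroxypentan-2-yl]oxy}-10βH-furanoeremophilan-3-one (furan-fused cis-decalin-3-one, 4β,5β-dimethyl; key-step product) | O=C1CC[C@@H]2[C@@H](O[C@@H](C)C[C@H](C)O)c3occ(C)c3C[C@]2(C)[C@H]1C | intermediate
22 | 9β-{[(2S)-4-oxopentan-2-yl]oxy}-10βH-furanoeremophilan-3-one | O=C1CC[C@@H]2[C@@H](O[C@@H](C)CC(C)=O)c3occ(C)c3C[C@]2(C)[C@H]1C | intermediate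
23 | 9β-hydroxy-10βH-furanoeremophilan-3-one | O=C1CC[C@@H]2[C@@H](O)c3occ(C)c3C[C@]2(C)[C@H]1C | intermediate
24 | 9β-(triethylsilyloxy)-10βH-furanoeremophilan-3-one | O=C1CC[C@@H]2[C@@H](O[Si](CC)(CC)CC)c3occ(C)c3C[C@]2(C)[C@H]1C | intermediate
25 | 9β-(triethylsilyloxy)-10βH-furanoeremophilan-3α-ol | O[C@@H]1CC[C@@H]2[C@@H](O[Si](CC)(CC)CC)c3occ(C)c3C[C@]2(C)[C@H]1C | intermediate
26 | (E)-non-3-en-2-one | CCCCC/C=C/C(C)=O | starting material
27 | ethyl (2E,4E)-3-methyldeca-2,4-dienoate | CCCCC/C=C/C(C)=C/C(=O)OCC | intermediate
28 | (2E,4E)-3-methyldeca-2,4-dien-1-ol | CCCCC/C=C/C(C)=C/CO | intermediate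
29 | (2E,4E)-3-methyldeca-2,4-dienal | CCCCC/C=C/C(C)=C/C=O | intermediate
30 | (2E,4E,6E)-5-methyldodeca-2,4,6-trienoic acid | CCCCC/C=C/C(C)=C/C=C/C(=O)O | intermediate
31 | 9β-(triethylsilyloxy)-10βH-furanoeremophilan-3α-yl (2E,4E,6E)-5-methyldodeca-2,4,6-trienoate | CCCCC/C=C/C(C)=C/C=C/C(=O)O[C@@H]1CC[C@@H]2[C@@H](O[Si](CC)(CC)CC)c3occ(C)c3C[C@]2(C)[C@H]1C | intermediate
32 | 9β-hydroxy-10βH-furanoeremophilan-3α-yl (2E,4E,6E)-5-methyldodeca-2,4,6-trienoate | CCCCC/C=C/C(C)=C/C=C/C(=O)O[C@@H]1CC[C@@H]2[C@@H](O)c3occ(C)c3C[C@]2(C)[C@H]1C | intermediate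
33 | (7(11)Z)-9β-hydroxy-8,12-dioxo-10βH-eremophil-7(11)-en-3α-yl (2E,4E,6E)-5-methyldodeca-2,4,6-trienoate | CCCCC/C=C/C(C)=C/C=C/C(=O)O[C@@H]1CC[C@@H]2[C@@H](O)C(=O)/C(=C(/C)C=O)C[C@]2(C)[C@H]1C | intermediate
34 | (7(11)Z)-9β,12-dihydroxy-8-oxo-10βH-eremophil-7(11)-en-3α-yl (2E,4E,6E)-5-methyldodeca-2,4,6-trienoate (CNP0226738.1; 3R,4R,5R,9R,10S) | CCCCC/C=C/C(C)=C/C=C/C(=O)O[C@@H]1CC[C@@H]2[C@@H](O)C(=O)/C(=C(/C)CO)C[C@]2(C)[C@H]1C | target

## Step count and least certain steps

Total step count: 24. Longest linear sequence: 16 steps (steps 1–5, 10–16, 21–24). The chain fragment (steps 6–9) and the acid (steps 17–20) are convergent branches.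

**Step 12 (key step).** The most likely failure is poor control of the face on which the retained alkoxy group ends relative to H10. The furan-conjugated oxocarbenium ion may react from the rotamer with the alkoxy group on the furan-oxygen side, which ends pseudo-equatorial and trans to H10. With the (S,S)-acetal this would pair the 9R ether with the mirror-image carbocycle. The auxiliary sense may also erode if ionisation runs ahead of C–C bond formation, and the discrete C5 cation may lose a proton before the enol silane closes ring A. The facial isomers are diastereomers because of the auxiliary, so they should be separable.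

Fallback, setting out from 5 and coming back at 23: aldehyde 5 is acetalised with (2R,4R)-pentane-2,4-diol to (4R,6R)-2-(3-bromo-4-methylfuran-2-yl)-4,6-dimethyl-1,3-dioxane F1. This is taken through the operations of steps 4, 5, 10 and 11 to the hydroxymethyl furan acetal F2, the chloromethyl furan acetal F3, the coupled silyloxy triene F4 and the enantiomeric-acetal enol silane F5. Cyclisation of F5 under the conditions of step 12 should then join the pseudo-equatorial ether to the natural (4R,5S,10S) carbocycle in 9α-{[(2R,4R)-4-hydroxypentan-2-yl]oxy}-10βH-furanoeremophilan-3-one F6. Dess–Martin oxidation gives the 9α-(4-oxopentan-2-yl) ether F7, and β-elimination as in step 14 gives 9α-hydroxy-10βH-furanoeremophilan-3-one F8. A Mitsunobu reaction with formic acid (PPh3, diisopropyl azodicarboxylate) inverts C9 to 3-oxo-10βH-furanoeremophilan-9β-yl formate F9, and KHCO3 in methanol returns 23.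

**Step 11.** The hydrogen transfer may be slow or unselective with this bulky diene (double-bond migration in place of 1,4-addition), and the silyl dienol ether may hydrolyse on handling.

Fallback, setting out from 15 and coming back at 20: amide 15 with EtMgBr gives (Z)-7-iodooct-6-en-3-one F10. Negishi coupling of F10 with zinc reagent 18 gives the ethyl ketone (Z)-8-{2-[(4S,6S)-4,6-dimethyl-1,3-dioxan-2-yl]-4-methylfuran-3-yl}-7-methyloct-6-en-3-one F11. Kinetic enolisation with lithium 2,2,6,6-tetramethylpiperidide and LiBr at −78 °C and trapping with TBSOTf gives the E enol silane 20 together with the C2-enol silane regioisomer F12. F12 cannot close ring A and is removed after the cyclisation.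

**Step 16.** Product-stability control may be incomplete, giving poor facial selectivity at C3, and the furfuryl C9–O bond may be cleaved reductively.

Fallback, setting out from 24 and coming back at 31: reduction with LiBH(s-Bu)3 should deliver hydride to the α face and give 9β-(triethylsilyloxy)-10βH-furanoeremophilan-3β-ol F13 cleanly. A Mitsunobu reaction of F13 with acid 30 installs the ester with inversion and gives 31. Elimination is the hazard to watch in that step.

**Step 24.** Chemoselectivity may be lost (attack on the C8 ketone, conjugate reduction of the enedione), and the product may cyclodehydrate to furan 32 if the work-up turns acidic.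

Fallback, setting out from 33 and coming back at 34: NaBH4 with CeCl3 in methanol reduces both carbonyl groups to the 8,9,12-triol F14. TBSCl and imidazole silylate only the primary C12 hydroxyl to give the 12-silyl ether F15. MnO2 oxidises the secondary allylic C8 hydroxyl to the 8-oxo 12-silyl ether F16. Bu4NF buffered with AcOH then gives 34.

## Further compounds

F1 | step 12 | (4R,6R)-2-(3-bromo-4-methylfuran-2-yl)-4,6-dimethyl-1,3-dioxane | Cc1coc(C2O[C@H](C)C[C@@H](C)O2)c1Br
F2 | step 12 | {2-[(4R,6R)-4,6-dimethyl-1,3-dioxan-2-yl]-4-methylfuran-3-yl}methanol | Cc1coc(C2O[C@H](C)C[C@@H](C)O2)c1CO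
F3 | step 12 | (4R,6R)-2-[3-(chloromethyl)-4-methylfuran-2-yl]-4,6-dimethyl-1,3-dioxane | Cc1coc(C2O[C@H](C)C[C@@H](C)O2)c1CCl
F4 | step 12 | (4R,6R)-2-{3-[(2Z,5Z)-6-(tert-butyldimethylsilyloxy)-2-methylocta-2,5,7-trien-1-yl]-4-methylfuran-2-yl}-4,6-dimethyl-1,3-dioxane | Cc1coc(C2O[C@H](C)C[C@@H](C)O2)c1C/C(C)=C\C/C=C(\O[Si](C)(C)C(C)(C)C)C=C
F5 | step 12 | (4R,6R)-2-{3-[(2Z,6E)-6-(tert-butyldimethylsilyloxy)-2-methylocta-2,6-dien-1-yl]-4-methylfuran-2-yl}-4,6-dimethyl-1,3-dioxane | Cc1coc(C2O[C@H](C)C[C@@H](C)O2)c1C/C(C)=C\CC\C(O[Si](C)(C)C(C)(C)C)=C/C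
F6 | step 12 | 9α-{[(2R,4R)-4-hydroxypentan-2-yl]oxy}-10βH-furanoeremophilan-3-one | O=C1CC[C@@H]2[C@H](O[C@H](C)C[C@@H](C)O)c3occ(C)c3C[C@]2(C)[C@H]1C
F7 | step 12 | 9α-{[(2R)-4-oxopentan-2-yl]oxy}-10βH-furanoeremophilan-3-one | O=C1CC[C@@H]2[C@H](O[C@H](C)CC(C)=O)c3occ(C)c3C[C@]2(C)[C@H]1C
F8 | step 12 | 9α-hydroxy-10βH-furanoeremophilan-3-one | O=C1CC[C@@H]2[C@H](O)c3occ(C)c3C[C@]2(C)[C@H]1C
F9 | step 12 | 3-oxo-10βH-furanoeremophilan-9β-yl formate | O=C1CC[C@@H]2[C@@H](OC=O)c3occ(C)c3C[C@]2(C)[C@H]1C
F10 | step 11 | (Z)-7-iodooct-6-en-3-one | CCC(=O)CC/C=C(/C)I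
F11 | step 11 | (Z)-8-{2-[(4S,6S)-4,6-dimethyl-1,3-dioxan-2-yl]-4-methylfuran-3-yl}-7-methyloct-6-en-3-one | Cc1coc(C2O[C@@H](C)C[C@H](C)O2)c1C/C(C)=C\CCC(=O)CC
F12 | step 11 | (4S,6S)-2-{3-[(2Z,5E)-6-(tert-butyldimethylsilyloxy)-2-methylocta-2,5-dien-1-yl]-4-methylfuran-2-yl}-4,6-dimethyl-1,3-dioxane | Cc1coc(C2O[C@@H](C)C[C@H](C)O2)c1C/C(C)=C\C/C=C(/O[Si](C)(C)C(C)(C)C)CC
F13 | step 16 | 9β-(triethylsilyloxy)-10βH-furanoeremophilan-3β-ol | O[C@H]1CC[C@@H]2[C@@H](O[Si](CC)(CC)CC)c3occ(C)c3C[C@]2(C)[C@H]1C
F14 | step 24 | (7(11)Z)-8,9β,12-trihydroxy-10βH-eremophil-7(11)-en-3α-yl (2E,4E,6E)-5-methyldodeca-2,4,6-trienoate (C8 epimers) | CCCCC/C=C/C(C)=C/C=C/C(=O)O[C@@H]1CC[C@@H]2[C@@H](O)C(O)/C(=C(/C)CO)C[C@]2(C)[C@H]1C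
F15 | step 24 | (7(11)Z)-12-(tert-butyldimethylsilyloxy)-8,9β-dihydroxy-10βH-eremophil-7(11)-en-3α-yl (2E,4E,6E)-5-methyldodeca-2,4,6-trienoate (C8 epimers) | CCCCC/C=C/C(C)=C/C=C/C(=O)O[C@@H]1CC[C@@H]2[C@@H](O)C(O)/C(=C(/C)CO[Si](C)(C)C(C)(C)C)C[C@]2(C)[C@H]1C
F16 | step 24 | (7(11)Z)-12-(tert-butyldimethylsilyloxy)-9β-hydroxy-8-oxo-10βH-eremophil-7(11)-en-3α-yl (2E,4E,6E)-5-methyldodeca-2,4,6-trienoate | CCCCC/C=C/C(C)=C/C=C/C(=O)O[C@@H]1CC[C@@H]2[C@@H](O)C(=O)/C(=C(/C)CO[Si](C)(C)C(C)(C)C)C[C@]2(C)[C@H]1C
A1 | alternative 1 | cis-fused 9,9-dimethoxy-4,5-dimethyloctal-3-en-8-one (target numbering) | CC1=CCC[C@@H]2C(OC)(OC)C(=O)CC[C@]12C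
A2 | alternative 2 | cis-fused 3α-(tert-butyldiphenylsilyloxy)-8-(tert-butyldimethylsilyloxy)-9-(4-methoxybenzyloxy)-5-methyloctal-8-en-4-one (target numbering) | CC(C)(C)[Si](c1ccccc1)(c1ccccc1)O[C@@H]3CC[C@@H]4C(OCc1ccc(OC)cc1)=C(O[Si](C)(C)C(C)(C)C)CC[C@]4(C)C3=O
A3 | alternative 3 | cis-fused 3β-(tert-butyldimethylsilyloxy)-4,5-dimethyloctal-6-en-8-one (target numbering) | CC(C)(C)[Si](C)(C)O[C@H]1CC[C@@H]2CC(=O)C=C[C@]2(C)[C@H]1C
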